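3 questions are put below, and each asks how a flask divides its substrate between target and isomer of the product.

| flask | substrate | free catalyst | remark | time |
|---|---|---|---|---|
| larch | 0.022 M | 6.8 mol% | run made earlier |  |
| teal | 0.020 M | 6.8 mol% |  | 15 min |
| grey | 0.0060 M | 5 mol% |  | 15 min |
| red | 0.020 M | 3 mol% |  | 15 min |
| violet | 0.020 M | 25 mol% |  | 15 min |
| green | 0.080 M | 2.5 mol% |  | 15 min |

larch run (percent of the substrate charged)

| time / min | target / % | isomer of the product / % |
|---|---|---|
| 1.33 | 26.6 | 7.5 |
| 2.50 | 41.5 | 12.2 |
| 4.00 | 53.2 | 16.9 |
| 5.00 | 58.8 | 19.2 |

(readings scatter by 0.3 percentage points)

- the numbers in the tables scatter by 0.3 percentage points (one standard deviation)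
- in a conversion other conformer counts as not yet reacted
- the share counts what is present at the end, not what went on to other products
- no earlier run changes the charge of free catalyst; that part of a forecast is a guess

- the flasks put in order of share of target in all that became target or isomer of the product, best first, at 15 min (teal / grey / red / violet / green)
- the share of target in all that became target or isomer of the product of the flask you put first, at 15 min
- the share of target in all that became target or isomer of the product of the flask you put last, at 15 min

Picture substrate as a tank with two drains, one to target, whose pace follows the free catalyst concentration, and one to isomer of the product. Ask first which inputs must be known well. In this picture time hardly counts, since two drains on one tank keep their ratio at any level. Substrate and loading count together, as their product. The larch reading counts moderately: its share slides from 78.0% to 75.4%, a drift of 2.6 percentage points. The guess matters too: larch has one catalyst charge and can't show whether the isomer drain follows catalyst. You assume it doesn't.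

Now the number. At 5.00 min, larch holds 58.8% of its charge as target and 19.2% as isomer of the product, a split of 3.06 at 1.50 mM of free catalyst. That reading gives 2.05 /mM, the split per unit of free catalyst, a selectivity factor. With free catalyst held at its charge and the isomer drain assumed not to follow it, multiply this by a flask's catalyst to get the split, and the share is split over one plus split. By this reckoning violet, with 5.00 mM, ranks first at 91.1%. Grey, with 0.300 mM, ranks last at 38.0%. Green, teal and red rank between, in that order.

The forecast says of the slide, “That fits target leaking slowly into isomer”, and gives grey > red > teal > green > violet, from 75% to 47%.

The flasks give violet > green > teal > red > grey, from 90.1% to 39.1%.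

    free catalyst + other conformer → free catalyst + isomer of the product (k = 53.0 /M/s)
    substrate + free catalyst → free catalyst + target (k = 2.70 /M/s)
    substrate ⇌ other conformer (K = 5.50, k = 0.00130 /s)
    free catalyst + target → spent catalyst (k = 0.0330 /M/s)

Against these, 2.05 /mM gave you 91.1% and 38.0%. On a flask like grey but with 8.5 mol% of free catalyst, it gives 51.1%, and that flask gives 51.4%. In grey, the steps to other conformer and to target ran side by side, each with 0.5 of its turnover up to 15.0 min behind it by 4.39 min, while free catalyst stood at 96.3% of its charge at 15.0 min. In violet, substrate was down to 0.224% by 7.50 min, and free catalyst went on taking target into spent catalyst, target sliding from 85.9% to 81.7% at 15.0 min, with isomer of the product at 8.95%.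

(All runs are calculated on assumed constants; scatter was added.)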